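**Plan**
Numbering (drimane): ring A = C1–C5 and C10 (C1 acyloxy carbinol, C4 CMe2, C5 tertiary carbinol, C10 quaternary carbon with CH3). Ring B = C5–C10 (C7=C8, C9–H). C11 is the formyl carbon on C9 and C12 the formyl carbon on C8.
Cuts, in order: the coumaroyl C(=O)–O1 ester bond. Next C7=C8 and C9–C10 together, which removes ring B and leaves a monocyclic aldehyde and a four-carbon enal. Then C10=CH2/C5–OH back to a 5,10-epoxide, C7HO back to a terminal alkyne, and C5–C6 back to an acetylide addition.
Enabling feature: in ring B, C8 is the α-carbon of the C12 enal, so C7=C8 is an aldol-condensation retron and C9 is the β-carbon of a C9=C8 enal. C9 is bonded to C10, whose CH3 is what one hydrogen atom makes from C10=CH2. C7 lies three bonds from C10 (C7–C6–C5–C10), so a C10 radical, an enal and a C7 aldehyde can close ring B in one radical–polar event with the C5 carbinol already in place.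
Forward order: ring A is bought and decorated (steps 1–8), ring B arises in step 9 and is dehydrated in step 10. The ester is joined in step 13, and one acidic fluoride step frees C11HO and the phenol.
Stereochemistry: C1 comes from a CBS reduction and C5 from epoxidation anti to the C1 silyl ether. C10 and C9 come from substrate control in step 9 (ring A chair, axial 4β-methyl). C9 carries a non-enolisable acetal until the last step.

Key step: step 9

Remark on the chemistry: the configuration drawn at C7 and C8 of 14 and 15 (both substituents equatorial) is the expected one. It has no consequence, since step 10 erases both centres.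

Step 1
Reactants: 1 4,4-dimethylcyclohexane-1,3-dione
Product: 2 2,4,4-trimethylcyclohexane-1,3-dione
Conditions: MeI, NaOH, H2O/dioxane, reflux
Reagents that add atoms: iodomethane CI
Why: Classical C-alkylation of a cyclohexane-1,3-dione enolate at the carbon between the two carbonyl groups should install the future C10 methyl group, and no lasting stereocentre forms because this carbon stays enolisable.

Step 2
Reactants: 2 2,4,4-trimethylcyclohexane-1,3-dione
Product: 3 3-isobutoxy-2,6,6-trimethylcyclohex-2-en-1-one
Conditions: i-BuOH, p-TsOH (cat.), toluene, Dean–Stark, reflux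
Reagents that add atoms: 2-methylpropan-1-ol CC(C)CO
Why: Acid-catalysed vinylogous ester formation with azeotropic removal of water should take place at the carbonyl remote from the gem-dimethyl group for steric reasons, which leaves the neopentyl carbonyl (future C5) free for addition.

Step 3
Reactants: 3 3-isobutoxy-2,6,6-trimethylcyclohex-2-en-1-one
Product: 5 3-ethynyl-2,4,4-trimethylcyclohex-2-en-1-one, via propargylic carbinol 4 (not isolated)
Conditions: HC≡CMgBr (3 equiv), THF, 0 °C to 40 °C; then 2 M HCl, rt
Reagents that add atoms: ethynylmagnesium bromide C#C[Mg]Br; water O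
Why: In this Stork–Danheiser enone transposition the small acetylide adds 1,2 to the vinylogous ester carbonyl and aqueous acid ionises carbinol 4 and hydrolyses the enol ether, which should form C5–C6 and turn C1 into the ketone.

Step 4
Reactants: 5 3-ethynyl-2,4,4-trimethylcyclohex-2-en-1-one
Product: 6 (R)-3-ethynyl-2,4,4-trimethylcyclohex-2-en-1-ol
Conditions: (S)-Me-CBS ((S)-1-methyl-3,3-diphenyltetrahydropyrrolo[1,2-c][1,3,2]oxazaborole, 15 mol %), catecholborane, toluene, −78 °C; then H2O
Reagents that add atoms: none
Why: Corey–Bakshi–Shibata reduction, with the methyl-substituted sp2 flank as the large group and the CH2 flank as the small group, should deliver hydride to one carbonyl face and set C1 as R, while catecholborane at low temperature leaves the alkyne alone.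

Step 5
Reactants: 6 (R)-3-ethynyl-2,4,4-trimethylcyclohex-2-en-1-ol
Product: 7 (R)-tert-butyl[(3-ethynyl-2,4,4-trimethylcyclohex-2-en-1-yl)oxy]dimethylsilane
Conditions: TBSCl, imidazole, DMF, rt
Reagents that add atoms: tert-butyldimethylsilyl chloride CC(C)(C)[Si](C)(C)Cl
Why: Standard silylation of a secondary allylic alcohol gives a bulky ether that steers the next step and survives base, borane and radical conditions.

Step 6
Reactants: 7 (R)-tert-butyl[(3-ethynyl-2,4,4-trimethylcyclohex-2-en-1-yl)oxy]dimethylsilane
Product: 8 5α,10α-epoxide, tert-butyl{[(1S,2R,6S)-6-ethynyl-1,5,5-trimethyl-7-oxabicyclo[4.1.0]heptan-2-yl]oxy}dimethylsilane (oxirane O trans to OTBS)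
Conditions: dimethyldioxirane, acetone/CH2Cl2, −20 °C to 0 °C
Reagents that add atoms: dimethyldioxirane CC1(C)OO1
Why: Electrophilic dioxirane epoxidation picks the only electron-rich π bond (the tetrasubstituted C5=C10 alkene, not the alkyne) and should come anti to the OTBS group, which sits pseudoaxial on the β face to escape allylic strain with the C10 methyl group, so the C5–O bond is set α.

Step 7
Reactants: 8 5α,10α-epoxide
Product: 9 3-(TBSO)-1-ethynyl-6,6-dimethyl-2-methylidenecyclohexan-1-ol (5α-OH trans to 1β-OTBS)
Conditions: LiN(iPr)2 (4 equiv), THF/Et2O, 0 °C to rt; then H2O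
Reagents that add atoms: none
Why: Base-induced isomerisation of an epoxide to an allylic alcohol by β-elimination can only break the C10–O bond here, because C4 is quaternary and C6 is an alkyne carbon, and it should take a proton from the open C10 methyl group rather than the shielded C1–H, which leaves the C5 configuration untouched.

Step 8
Reactants: 9 3-(TBSO)-1-ethynyl-6,6-dimethyl-2-methylidenecyclohexan-1-ol
Product: 11 2-[3-(TBSO)-1-hydroxy-6,6-dimethyl-2-methylidenecyclohexyl]acetaldehyde (1β-OTBS 5α-OH), via alkenylborane 10 (not isolated)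
Conditions: Cy2BH (2.2 equiv, preformed), THF, 0 °C; then 30% H2O2, NaH2PO4/Na2HPO4 buffer (pH 7), 0 °C
Reagents that add atoms: hydrogen peroxide OO
Why: Anti-Markovnikov hydroboration–oxidation of a terminal alkyne with a bulky dialkylborane, which reacts faster with the alkyne than with the flanked 1,1-disubstituted alkene, should give the aldehyde after buffered oxidation and enol tautomerisation.

Step 9
Reactants: 11 2-[3-(TBSO)-1-hydroxy-6,6-dimethyl-2-methylidenecyclohexyl]acetaldehyde; 12 (E)-4,4-dimethoxybut-2-enal
Product: 14 1β-TBSO-5α,7β-dihydroxy-11,11-dimethoxydriman-12-al (trans-decalin; 8α-CHO; 9β-CH(OMe)2), via ring-open iron enolate 13 (not isolated)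
Conditions: Fe(acac)3 (0.3 equiv), PhSiH2(OiPr) (2 equiv), 12 (3 equiv), i-PrOH/1,2-dichloroethane, argon, 0 °C to rt
Reagents that add atoms: none
Why: An iron hydride formed from Fe(acac)3 and the silane transfers a hydrogen atom to the CH2 terminus of the only alkene of 11, the tertiary C10 radical adds to C9 (the β-carbon of enal 12), divalent iron reduces the resulting α-formyl radical to the trivalent iron enolate 13, and this enolate attacks the C7 aldehyde. The closest known reaction type is the hydrogen-atom-transfer-initiated radical–polar crossover annulation (Giese addition followed by aldol cyclisation) of γ,δ-unsaturated aldehydes with α,β-unsaturated aldehydes. Ring B closes by a 6-(enolexo)-exo-trig aldol addition through a chair in which C6 and C9 are both equatorial on ring A, which is the trans-decalin. C10 is controlled by the ring A chair of 11 (OTBS and CH2CHO equatorial, 5-OH axial): the axial 4β-methyl group is 1,3-diaxial to the β lobe of the radical, so C9 should bond from the α face and the new methyl group becomes β. C9 is controlled by the staggered approach that puts its hydrogen between C1 and C5 and the branched acetal carbon next to the smaller C1 flank, which gives 9α-H, while C8 (formyl equatorial) and C7 (hydroxyl equatorial) follow from the chair and are erased in step 10. The step needs hydrogen-atom transfer to the electron-neutral 1,1-disubstituted alkene in the presence of excess enal and β-regioselective radical addition, and both should be secured by the polarity match of a nucleophilic tertiary radical with the enal and by the acetal, which leaves only one carbonyl-conjugated alkene terminus.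

Step 10
Reactants: 14 1β-TBSO-5α,7β-dihydroxy-11,11-dimethoxydriman-12-al
Product: 16 1β-TBSO-5α-hydroxy-11,11-dimethoxydrim-7-en-12-al, via C7 mesylate 15 (not isolated)
Conditions: MsCl (1.3 equiv), Et3N (4 equiv), CH2Cl2, −20 °C to rt
Reagents that add atoms: none
Why: Mesylation of the secondary 7-hydroxyl (the axial tertiary 5-hydroxyl between two quaternary carbons should not compete) and E1cB elimination through the C12 enolate should give the conjugated C7=C8 enal, and C9 is safe because its acetal substituent does not acidify it.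

Step 11
Reactants: 16 1β-TBSO-5α-hydroxy-11,11-dimethoxydrim-7-en-12-al
Product: 17 1β,5α-dihydroxy-11,11-dimethoxydrim-7-en-12-al
Conditions: Bu4NF, AcOH (1:1), THF, rt to 40 °C
Reagents that add atoms: none
Why: Fluoride-induced Si–O cleavage buffered by acetic acid should free the 1β-hydroxyl without ionising the acetal or exposing the δ-hydroxy enal to strong base.

Step 12
Reactants: 18 (E)-p-coumaric acid
Product: 20 (E)-4-(tert-butyldimethylsilyloxy)cinnamic acid, via bis-silylated coumarate 19 (not isolated)
Conditions: TBSCl (2.5 equiv), imidazole, DMF, rt; then AcOH/THF/H2O, rt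
Reagents that add atoms: tert-butyldimethylsilyl chloride CC(C)(C)[Si](C)(C)Cl
Why: Exhaustive silylation followed by selective hydrolysis of the labile silyl ester, while the aryl silyl ether resists mild aqueous acid, is the standard way to a phenol-protected cinnamic acid and does not touch the E alkene.

Step 13
Reactants: 17 1β,5α-dihydroxy-11,11-dimethoxydrim-7-en-12-al; 20 (E)-4-(tert-butyldimethylsilyloxy)cinnamic acid
Product: 22 1β-[(E)-4-(TBSO)cinnamoyloxy]-5α-hydroxy-11,11-dimethoxydrim-7-en-12-al, via mixed anhydride 21 (not isolated)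
Conditions: 20, 2,4,6-trichlorobenzoyl chloride, Et3N, toluene, rt; then 17, DMAP, toluene, rt to 60 °C
Reagents that add atoms: none
Why: Yamaguchi esterification through the mixed anhydride and its acylpyridinium ion is a method of choice for hindered secondary alcohols, acylates O1 with retention at C1, and should ignore the tertiary 5-hydroxyl.

Step 14
Reactants: 22 1β-[(E)-4-(TBSO)cinnamoyloxy]-5α-hydroxy-11,11-dimethoxydrim-7-en-12-al
Product: 23 1β-[(E)-p-coumaroyloxy]-5α-hydroxydrim-7-ene-11,12-dial (target)
Conditions: 48% aq HF, MeCN, 0 °C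
Reagents that add atoms: water O
Why: Aqueous HF should cleave the aryl silyl ether and hydrolyse the dimethyl acetal in one mildly acidic operation, under which the 9β-formyl group, prone to epimerise under base, should keep its configuration.

**Compound list**
1 | 4,4-dimethylcyclohexane-1,3-dione | CC1(C)CCC(=O)CC1=O | starting material
2 | 2,4,4-trimethylcyclohexane-1,3-dione | CC1C(=O)CCC(C)(C)C1=O | intermediate
3 | 3-isobutoxy-2,6,6-trimethylcyclohex-2-en-1-one | CC(C)COC1=C(C)C(=O)C(C)(C)CC1 | intermediate
4 | 1-ethynyl-3-isobutoxy-2,6,6-trimethylcyclohex-2-en-1-ol (racemic, transient) | CC(C)COC1=C(C)C(O)(C#C)C(C)(C)CC1 | intermediate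
5 | 3-ethynyl-2,4,4-trimethylcyclohex-2-en-1-one | CC1=C(C#C)C(C)(C)CCC1=O | intermediate
6 | (R)-3-ethynyl-2,4,4-trimethylcyclohex-2-en-1-ol | CC1(C)CC[C@@H](O)C(C)=C1C#C | intermediate
7 | TBS ether of 6 | CC1(C)CC[C@@H](O[Si](C)(C)C(C)(C)C)C(C)=C1C#C | intermediate
8 | 5α,10α-epoxide of 7 (oxirane O trans to OTBS) | CC1(C)CC[C@@H](O[Si](C)(C)C(C)(C)C)[C@]2(C)O[C@]12C#C | intermediate
9 | 3-(TBSO)-1-ethynyl-6,6-dimethyl-2-methylidenecyclohexan-1-ol (OH trans to OTBS) | CC1(C)CC[C@@H](O[Si](C)(C)C(C)(C)C)C(=C)[C@@]1(O)C#C | intermediate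
10 | (E)-alkenyl(dicyclohexyl)borane from 9 | CC1(C)CC[C@@H](O[Si](C)(C)C(C)(C)C)C(=C)[C@@]1(O)/C=C/B(C2CCCCC2)C2CCCCC2 | intermediate
11 | 2-[3-(TBSO)-1-hydroxy-6,6-dimethyl-2-methylidenecyclohexyl]acetaldehyde | CC1(C)CC[C@@H](O[Si](C)(C)C(C)(C)C)C(=C)[C@@]1(O)CC=O | intermediate
12 | (E)-4,4-dimethoxybut-2-enal (fumaraldehyde mono(dimethyl acetal)) | COC(OC)/C=C/C=O | starting material
13 | ring-open Giese adduct, iron enolate at C8 drawn as its enol | CC1(C)CC[C@@H](O[Si](C)(C)C(C)(C)C)[C@](C)([C@@H](C(OC)OC)C=CO)[C@@]1(O)CC=O | intermediate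
14 | 1β-TBSO-5α,7β-dihydroxy-11,11-dimethoxydriman-12-al | CC1(C)CC[C@@H](O[Si](C)(C)C(C)(C)C)[C@]2(C)[C@@H](C(OC)OC)[C@H](C=O)[C@@H](O)C[C@@]12O | intermediate
15 | 7β-mesylate of 14 | CC1(C)CC[C@@H](O[Si](C)(C)C(C)(C)C)[C@]2(C)[C@@H](C(OC)OC)[C@H](C=O)[C@@H](OS(C)(=O)=O)C[C@@]12O | intermediate
16 | 1β-TBSO-5α-hydroxy-11,11-dimethoxydrim-7-en-12-al | CC1(C)CC[C@@H](O[Si](C)(C)C(C)(C)C)[C@]2(C)[C@@H](C(OC)OC)C(C=O)=CC[C@@]12O | intermediate
17 | 1β,5α-dihydroxy-11,11-dimethoxydrim-7-en-12-al | CC1(C)CC[C@@H](O)[C@]2(C)[C@@H](C(OC)OC)C(C=O)=CC[C@@]12O | intermediate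
18 | (E)-p-coumaric acid | OC(=O)/C=C/c1ccc(O)cc1 | starting material
19 | TBS (E)-4-(TBSO)cinnamate | CC(C)(C)[Si](C)(C)Oc1ccc(/C=C/C(=O)O[Si](C)(C)C(C)(C)C)cc1 | intermediate
20 | (E)-4-(tert-butyldimethylsilyloxy)cinnamic acid | CC(C)(C)[Si](C)(C)Oc1ccc(/C=C/C(=O)O)cc1 | intermediate
21 | mixed anhydride of 20 and 2,4,6-trichlorobenzoic acid | CC(C)(C)[Si](C)(C)Oc1ccc(/C=C/C(=O)OC(=O)c2c(Cl)cc(Cl)cc2Cl)cc1 | intermediate
22 | 1β-[(E)-4-(TBSO)cinnamoyloxy]-5α-hydroxy-11,11-dimethoxydrim-7-en-12-al | CC1(C)CC[C@@H](OC(=O)/C=C/c3ccc(O[Si](C)(C)C(C)(C)C)cc3)[C@]2(C)[C@@H](C(OC)OC)C(C=O)=CC[C@@]12O | intermediate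
23 | 1β-[(E)-p-coumaroyloxy]-5α-hydroxydrim-7-ene-11,12-dial | CC1(C)CC[C@@H](OC(=O)/C=C/c2ccc(O)cc2)[C@]2(C)[C@@H](C=O)C(C=O)=CC[C@@]12O | target

Total step count: 14. Longest linear sequence: 13 (steps 1–11, 13, 14).

**Steps most likely to fail**

Step 9. The congested tertiary radical may add too slowly to a β-substituted enal. Premature reduction of the radical, protonation of the enolate before ring closure, or poor face selectivity at C10 or C9 could then take over.
- The fallback sets out from 7 and returns at 16.
- Semihydrogenation (H2, Pd/CaCO3 poisoned by Pb(OAc)2, quinoline) would give the vinyl diene F1.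
- A thermal Diels–Alder reaction with dimethyl acetylenedicarboxylate (toluene, sealed tube, 120 °C), anti to the silyl ether, would form the same C7–C8 and C9–C10 bonds and give the cyclohexadiene diester F2.
- LiN(iPr)2 at −78 °C removes a doubly allylic C7 proton. Kinetic protonation at C9 from the α face would then give the conjugated 5,7-diene diester F3.
- mCPBA should epoxidise the electron-richer γ,δ-alkene from the α face to give the 5α,6α-epoxide F4.
- LiAlH4 would reduce both esters and open the oxirane at C6 in the trans-diaxial sense to give the triol F5.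
- Swern oxidation ((COCl)2, DMSO, Et3N, −78 °C) would give the dialdehyde F6.
- Selective acetalisation of the non-conjugated C11 aldehyde (HC(OMe)3, MeOH, PPTS) leads back to 16.

Step 6. Facial selectivity may be poor, because the pseudoaxial methyl group at C4 on the α face competes with the silyl ether on the β face.
- The fallback sets out from 5 and returns at 8.
- Reduction with (R)-Me-CBS and catecholborane would give the enantiomeric (S)-alcohol F7.
- Hydroxyl-directed epoxidation (VO(acac)2, t-BuOOH) places the oxirane syn to the 1α-hydroxyl and so on the required α face, giving the syn-epoxy alcohol F8.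
- Mitsunobu inversion (PPh3, DIAD, 4-nitrobenzoic acid) would give the 1β-nitrobenzoate F9.
- Methanolysis (K2CO3, MeOH) would give the anti-epoxy alcohol F10.
- Silylation (TBSCl, imidazole) gives 8.

Step 13. Acylation of the neopentyl 1β-hydroxyl next to the C11 acetal may be sluggish, and the δ-hydroxy enal may erode under base on prolonged heating.
- The fallback sets out from 17 and returns at 22.
- The small and very reactive acryloyl chloride (Et3N, DMAP, CH2Cl2, 0 °C) would give the 1β-acrylate F11.
- The aryl-bearing alkene carbon is then attached by E-selective cross metathesis with 4-(tert-butyldimethylsilyloxy)styrene (second-generation Hoveyda–Grubbs catalyst, CH2Cl2, 40 °C). The trisubstituted enal should be inert to this catalyst, and the product is 22.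

**Further compounds**
F1 | step 9 | (R)-tert-butyl[(2,4,4-trimethyl-3-vinylcyclohex-2-en-1-yl)oxy]dimethylsilane | CC1(C)CC[C@@H](O[Si](C)(C)C(C)(C)C)C(C)=C1C=C
F2 | step 9 | dimethyl 1β-TBSO-drima-5,8-diene-11,12-dioate | CC1(C)CC[C@@H](O[Si](C)(C)C(C)(C)C)[C@]2(C)C(C(=O)OC)=C(C(=O)OC)CC=C12
F3 | step 9 | dimethyl 1β-TBSO-drima-5,7-diene-11,12-dioate (9β-CO2Me) | CC1(C)CC[C@@H](O[Si](C)(C)C(C)(C)C)[C@]2(C)[C@@H](C(=O)OC)C(C(=O)OC)=CC=C12
F4 | step 9 | dimethyl 1β-TBSO-5α,6α-epoxydrim-7-ene-11,12-dioate | CC1(C)CC[C@@H](O[Si](C)(C)C(C)(C)C)[C@]2(C)[C@@H](C(=O)OC)C(C(=O)OC)=C[C@@H]3O[C@]123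
F5 | step 9 | 1β-TBSO-drim-7-ene-5α,11,12-triol | CC1(C)CC[C@@H](O[Si](C)(C)C(C)(C)C)[C@]2(C)[C@@H](CO)C(CO)=CC[C@@]12O
F6 | step 9 | 1β-TBSO-5α-hydroxydrim-7-ene-11,12-dial | CC1(C)CC[C@@H](O[Si](C)(C)C(C)(C)C)[C@]2(C)[C@@H](C=O)C(C=O)=CC[C@@]12O
F7 | step 6 | (S)-3-ethynyl-2,4,4-trimethylcyclohex-2-en-1-ol | CC1(C)CC[C@H](O)C(C)=C1C#C
F8 | step 6 | syn-epoxy alcohol (1α-OH, 5α,10α-epoxide) | CC1(C)CC[C@H](O)[C@]2(C)O[C@]12C#C
F9 | step 6 | 1β-(4-nitrobenzoate) of the 5α,10α-epoxide | CC1(C)CC[C@@H](OC(=O)c3ccc(cc3)[N+](=O)[O-])[C@]2(C)O[C@]12C#C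
F10 | step 6 | anti-epoxy alcohol (1β-OH, 5α,10α-epoxide) | CC1(C)CC[C@@H](O)[C@]2(C)O[C@]12C#C
F11 | step 13 | 1β-acryloyloxy-5α-hydroxy-11,11-dimethoxydrim-7-en-12-al | CC1(C)CC[C@@H](OC(=O)C=C)[C@]2(C)[C@@H](C(OC)OC)C(C=O)=CC[C@@]12O
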